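## Structural features

The target is a flavonol: a 4H-chromen-4-one (benzo ring A fused to pyranone ring C) carrying phenyl ring B on C2 through the single bond C2–C1'. It has no stereocentre, so no stereocentres adjoin and nothing has to be controlled in three dimensions. The complexity lies in nine oxygens: ring A has OH at C5 (hydrogen-bonded to the C4 carbonyl), OMe at C7 and C8 and H at C6; ring C has the enolic 3-OH; ring B has OH at C2' and C4', OMe at C5' and H at C3' and C6'. Fragile parts are the electron-rich ring B once its phenols are free (easily oxidised), C2 of the pyranone (opened by hard nucleophiles), and the 5,7,8-trioxygenated ring A, which can isomerise to the 5,6,7 pattern by ring opening and reclosure in hot protic acid. The real difficulty is differentiation of oxygens: four hydroxyls must be freed while three methyl ethers stay, and two of those sit beside a hydroxyl (C5' next to C4') or between two oxygens (C8). The key step exploits ring B: O at C2' and OMe at C5' are para, C1' carries C2 of ring C and C6' carries hydrogen. That is the 4-methoxyphenol pattern which an alkoxycarbene chromium benzannulation assembles from a carbene carbon (C5'), an alkyne (C6', C1'), carbon monoxide (C2') and an alkenyl unit (C3', C4').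

## Logic of the disconnections

**22 to 21.** Three O–C bonds are cut: benzyl at O3, methoxymethyl at O4' and methyl at O5. All three can fall to one boron trihalide treatment, and the O5 methyl is the only methyl ether chelated to the C4 carbonyl. The gain is that the polar, oxidation-prone tetraphenol appears only in the last flask. The demand is chemoselectivity: the methyls at O7, O8 and O5' must survive.

**21 to 13 and 19.** The bonds C5'–C6', C1'–C2' and C2'–C3' are cut, which takes ring B apart completely. The cut is made here because the para relation of the free C2' hydroxyl and the C5' methoxyl is the signature of a carbene–alkyne–CO benzannulation, and the two ring B oxygens at C2' and C4' emerge already distinguished. The gain is one ring and three C–C bonds in one convergent operation, with ring B traced to a two-carbon alkyne, a three-carbon carbene ligand and CO. The demand is one orientation of alkyne insertion, CO incorporation, and tolerance of the conjugated pyranone in 13.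

**19 to 15 and 16.** The carbene carbon–vinyl carbon bond and the O–CH3 bond are cut. This reduces the complex to a metal carbonyl, a vinyl anion equivalent and a methyl cation equivalent. The demand is clean α-metalation of 15 (via 17) and O-alkylation of the acylmetalate 18.

**15 to 14.** The C=C bond is traced to loss of HBr. This links the vinyl ether to a catalogue bromide and avoids handling a chloromethyl ether. The demand is only that the volatile product be removed as it forms.

**13 to 12, then to 10 and 11.** The C–Si bond and then the C2–C(sp) bond are cut. The silyl group makes the two-carbon unit a storable, mono-reactive partner. The demand is a coupling at C2 that no nucleophile intercepts and a desilylation that the activated alkyne survives; a tertiary amine and buffered fluoride answer this.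

**10 to 8.** The C2–I bond is cut (via 9). C2–H is the only hydrogen on ring C, and it is acidified by O1 and flanked by the O3 substituent. The demand is deprotonation without ring opening and without attack at the benzylic CH2, which is why the O3 benzyl group, inert to amide base at low temperature and to palladium and fluoride later, is kept.

**8 to 7 and 5.** The O3–benzyl bond and then the C3–O bond are cut. Installing O3 on a preformed chromone avoids α-alkoxyacetyl electrophiles, which tend to decarbonylate under the Lewis acids needed for ring A acylation. The demand is an oxidant that attacks C2=C3 and not the trimethoxyarene.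

**5 to 3.** The bonds O1–C2 and C2–C3 are cut, which removes the single carbon C2. This leaves an o-hydroxyaryl methyl ketone and a one-carbon amide acetal. The demand is only that the phenol, not the C6 methoxyl, closes the ring, which is automatic.

**3 to 1.** The aryl–carbonyl bond (future C4–C4a) and one O–CH3 bond (future O1) are cut. The symmetric arene 1 has two equivalent free positions, so acylation is unambiguous. The demand is selective cleavage of the one ortho methyl ether that is buttressed by a neighbouring methoxyl (via 2).

## Other disconnections considered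

**Alternative 1:** The cut is the single bond C2–C1' between rings C and B, made intramolecular by a methylene acetal tying O3 to O2'.

- *Forward step.* The bridged flavonol A1 would arise from the aryl bromide A2, 3-{[5-(benzyloxy)-2-bromo-4-methoxyphenoxy]methoxy}-5,7,8-trimethoxychromen-4-one, an O-alkylation product of 7. Zerovalent palladium (from Pd(OAc)2 and PCy3·HBF4, with K2CO3 and pivalic acid) should add to C1'–Br. The divalent arylpalladium pivalate should cleave C2–H by concerted metalation–deprotonation and eliminate reductively to the dioxepine.
- *In favour.* Ring B arrives complete, so its oxygen pattern is never in question. C2–H is the only C–H on ring C. The metal is catalytic. A2 branches from 7, so iodination, alkynylation, desilylation and both carbene steps would disappear.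
- *Against it here.* The mixed formal between an enol and a phenol must be made unsymmetrically, with symmetrical formals as likely by-products. The bromophenol half needs its bromine placed ortho to the acetal oxygen and not ortho to the benzyloxy group. Closure runs through an eight-membered palladacycle to a seven-membered ring with a twisted biaryl axis. The tether is overhead that must be removed.
- *Comparison.* On structure, this plan takes ring B from the aromatic pool, whereas the chosen plan fixes every ring B substituent by connectivity; neither makes a stereocentre. On mechanism, both are well-understood organometallic sequences. The direct arylation is the better on metal economy and waste; the benzannulation is the better on convergence (three C–C bonds, no tether). On step economy the alternative is at least the equal and probably the better, since formal, benzyl ether and C5 methyl ether could fall to the same boron trihalide treatment.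

**Alternative 2:** The cut removes three bonds of ring C (O1–C8a, C4–C4a and O1–C2), so ring A comes from an aryne and C2, C3, C4 with ring B from an arylpropiolic acid.

- *Forward step.* The flavone A3 would arise from the silyl triflate A4, 5-methoxy-3-(methoxymethoxy)-2-(trimethylsilyl)phenyl trifluoromethanesulfonate, and the acid A5, 3-[2,4-bis(benzyloxy)-5-methoxyphenyl]prop-2-ynoic acid. CsF should release the aryne. The carboxylate oxygen should add at the aryne carbon remote from the methoxymethoxy group (C8a). The aryl anion next to that group (C4a) should attack the ester carbonyl, and the freed phenoxide should close ring C by 6-endo oxa-Michael addition to the ynone.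
- *In favour.* No transition metal is needed. Three bonds form in one flask from two separately made halves. The orientation of addition is steered by the inductive effect of the alkoxy group flanking the aryne.
- *Against it here.* A3 is two oxygens short: it has neither O3 nor the C8 methoxyl. Both would need late oxidations of an electron-rich flavone (C3 through an enolate or epoxide, C8 through para-hydroxylation of the freed C5 phenol and selective methylation). An aryne already carrying the C8 methoxyl would be flanked by alkoxy groups on both sides and lose its orientation. 5-exo closure to an aurone competes with flavone formation.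
- *Comparison.* On mechanism, the alternative equals the chosen step in bonds formed (three) and is the better in needing no metal. On structure it is the weaker, because 21 already carries all nine oxygens of the target and A3 does not. On step economy it is the weaker: the chosen plan needs one operation after the key step, this one needs several oxidation and protection steps.

**Alternative 3:** The cut is C4a–C5, so ring A is grown onto a pyranone that serves as ring C.

- *Forward step.* The flavonol A6 would arise on heating the β-keto ester A7, tert-butyl 4-{5-(benzyloxy)-6-[2,4-bis(benzyloxy)-5-methoxyphenyl]-4-oxo-4H-pyran-2-yl}-4-methoxy-3-oxobutanoate. Loss of the ester alcohol should give an acylketene. Its dienol form should close by 6π electrocyclisation onto the pyranone double bond and aromatise to the 5,7-dihydroxy-8-methoxy ring A.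
- *In favour.* Kojic acid A8 supplies ring C with O3 already in place, so no C3 oxidation is needed; on this point the alternative is the better, since the chosen route spends step 3 on it. Ring A's oxygen pattern is fixed by connectivity, which equals the logic applied to ring B in the chosen plan. The key step needs no metal.
- *Against it here.* A7 is far from A8: C6 arylation, adjustment of the hydroxymethyl carbon to a methoxy-bearing ketone chain and β-keto ester extension are all needed. The electrocyclisation must engage a double bond that belongs to a vinylogous ester and needs one enol geometry. The free acylketene can dimerise or be recaptured. Afterwards the C7 hydroxyl must be methylated in the presence of the C5 hydroxyl (helped by chelation of the latter) and three benzyl groups removed.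
- *Comparison.* On mechanism, both key steps end in the same 6π closure of a dienylketene, metal-bound in the chosen plan and free here; the alternative is the better in using only heat. On structure, the alternative builds ring A and the chosen plan ring B, each by connectivity. On step economy the chosen plan is the better, because its ketene is assembled in the flask from three simple parts, while A7 must be built linearly.

Key step: step 10

Remark on the chemistry: the connectivities of 13, 19 and 21 agree with the atom mapping of the benzannulation and are used unchanged. The only addition is 20, the η6-Cr(CO)3 complex in which the new phenol first appears. CO ligands are written in SMILES as formal Cr=C=O units, and 20 as arene plus Cr(CO)3 fragment joined by a dot.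

Assumption: 14 is taken as a catalogue chemical.

## Steps

Step 1
Reactants: 1 1,2,3,5-tetramethoxybenzene
Product: 3 1-(2-hydroxy-3,4,6-trimethoxyphenyl)ethan-1-one, via 1-(2,3,4,6-tetramethoxyphenyl)ethan-1-one 2 (not isolated)
Conditions: AcCl, AlCl3, Et2O, 0 °C to rt; then aq. HCl
Reagents that add atoms: acetyl chloride, CC(Cl)=O
Why: Friedel–Crafts acylation at one of the two equivalent free positions; the aluminium chelate of the ketone then loses the methyl of the ortho methoxyl that is buttressed by a neighbouring methoxyl (C2), the usual site of chelation-controlled ether cleavage, and limiting AlCl3 and temperature keeps the C6 methoxyl.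

Step 2
Reactants: 3 1-(2-hydroxy-3,4,6-trimethoxyphenyl)ethan-1-one
Product: 5 5,7,8-trimethoxy-4H-chromen-4-one, via enaminone 4 (not isolated)
Conditions: Me2NCH(OMe)2, toluene, 100 °C; then conc. HCl, CH2Cl2, 40 °C
Reagents that add atoms: N,N-dimethylformamide dimethyl acetal, COC(OC)N(C)C
Why: Condensation of the methyl ketone with the amide acetal gives the enaminone; acid-promoted conjugate addition of the phenol and loss of dimethylamine closes the pyranone (standard chromone synthesis).

Step 3
Reactants: 5 5,7,8-trimethoxy-4H-chromen-4-one
Product: 7 3-hydroxy-5,7,8-trimethoxy-4H-chromen-4-one, via 2,3-epoxychromanone 6 (not isolated)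
Conditions: DMDO (acetone solution), CH2Cl2, 0 °C to rt; then p-TsOH·H2O (cat.), CH2Cl2, rt
Reagents that add atoms: dimethyldioxirane, CC1(C)OO1
Why: Dioxirane epoxidation of the chromone C2=C3 bond under neutral conditions, then acid-catalysed opening at the acetal carbon C2 and loss of H3 give the 3-hydroxychromone; the cis-fused epoxide centres are transient and racemic.

Step 4
Reactants: 7 3-hydroxy-5,7,8-trimethoxy-4H-chromen-4-one
Product: 8 3-(benzyloxy)-5,7,8-trimethoxy-4H-chromen-4-one
Conditions: BnBr, K2CO3, DMF, rt
Reagents that add atoms: benzyl bromide, BrCc1ccccc1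
Why: Williamson O-alkylation of the acidic enolic 3-hydroxyl.

Step 5
Reactants: 8 3-(benzyloxy)-5,7,8-trimethoxy-4H-chromen-4-one
Product: 10 3-(benzyloxy)-2-iodo-5,7,8-trimethoxy-4H-chromen-4-one, via 2-lithiochromone 9 (not isolated)
Conditions: LiN(i-Pr)2, THF, −78 °C; then I2, THF, −78 °C
Reagents that add atoms: iodine, II
Why: Kinetic deprotonation of C2–H, the only vinylic hydrogen, acidified by O1 and the adjacent benzyloxy oxygen (the C2 lithiation known for 3-substituted chromones), then iodinolysis; low temperature suppresses ring opening and benzylic deprotonation.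

Step 6
Reactants: 10 3-(benzyloxy)-2-iodo-5,7,8-trimethoxy-4H-chromen-4-one; 11 trimethylsilylacetylene
Product: 12 3-(benzyloxy)-5,7,8-trimethoxy-2-[(trimethylsilyl)ethynyl]-4H-chromen-4-one
Conditions: Pd(PPh3)2Cl2 (cat.), CuI (cat.), Et3N, THF, rt, Ar
Reagents that add atoms: none
Why: Sonogashira coupling; the 2-iodochromone is a vinylogous acyl iodide that adds readily to zerovalent palladium, and a tertiary amine is used so that no amine substitutes at C2.

Step 7
Reactants: 12 3-(benzyloxy)-5,7,8-trimethoxy-2-[(trimethylsilyl)ethynyl]-4H-chromen-4-one
Product: 13 3-(benzyloxy)-2-ethynyl-5,7,8-trimethoxy-4H-chromen-4-one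
Conditions: Bu4NF, AcOH, THF, −20 °C
Reagents that add atoms: none
Why: Fluoride-induced protodesilylation; buffering with acetic acid keeps the medium non-basic so that neither the activated alkyne nor the pyranone is attacked.

Step 8
Reactants: 14 1-bromo-2-(methoxymethoxy)ethane
Product: 15 (methoxymethoxy)ethene
Conditions: KOH (powder), neat, 110 °C, product distilled out
Reagents that add atoms: none
Why: Base-induced E2 dehydrobromination of a 2-bromoethyl ether, a standard entry to vinyl ethers; continuous distillation protects the volatile product.

Step 9
Reactants: 15 (methoxymethoxy)ethene; 16 chromium hexacarbonyl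
Product: 19 pentacarbonyl[methoxy(1-(methoxymethoxy)vinyl)carbene]chromium, via 1-(methoxymethoxy)vinyllithium 17 (not isolated), via lithium acylchromate 18 (not isolated)
Conditions: s-BuLi, THF, −78 to −30 °C; Cr(CO)6, THF, −78 to 0 °C; solvent exchange; MeOTf, CH2Cl2, 0 °C
Reagents that add atoms: methyl trifluoromethanesulfonate, COS(=O)(=O)C(F)(F)F
Why: α-Lithiation of the vinyl ether (assisted by the acetal oxygens), addition of the vinyllithium to a carbonyl ligand and O-methylation of the acylchromate by a hard methylating agent: the classical synthesis of an alkoxycarbene complex of zerovalent chromium.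

Step 10
Reactants: 13 3-(benzyloxy)-2-ethynyl-5,7,8-trimethoxy-4H-chromen-4-one; 19 pentacarbonyl[methoxy(1-(methoxymethoxy)vinyl)carbene]chromium
Product: 21 3-(benzyloxy)-2-[2-hydroxy-5-methoxy-4-(methoxymethoxy)phenyl]-5,7,8-trimethoxy-4H-chromen-4-one, via tricarbonylchromium arene complex 20 (not isolated)
Conditions: 19 (1.5 equiv), THF (degassed), 50 °C, Ar; then air, Et2O, rt
Reagents that add atoms: none
Why: Dötz benzannulation of an alkenyl(methoxy)carbene complex of zerovalent chromium with a terminal alkyne. Loss of one CO from 19 (possibly helped by the hemilabile acetal oxygen) lets the alkyne of 13 bind; insertion into Cr=C joins the unsubstituted alkyne carbon to the carbene carbon (C5'–C6') and turns the chromone-bearing carbon into the new carbene centre. CO insertion at that centre gives a chromium-bound dienylketene (C1'–C2'), and thermal 6π electrocyclisation of the ketene carbon onto the CH2 terminus of the alkoxyvinyl unit (C2'–C3') closes the six-membered ring B as a cyclohexadienone, which tautomerises to the phenol held as the Cr(CO)3 complex 20; air then releases 21. The closest known cases are benzannulations of isopropenyl and of cyclic α-alkoxyalkenyl (dihydropyranyl) methoxycarbene complexes with terminal alkynes. No stereocentre is formed. The step needs one orientation of alkyne insertion, secured by the size difference between hydrogen and the 3-benzyloxychromon-2-yl group on the two alkyne carbons, and phenol formation in preference to CO-free cyclisation, favoured by an alkenyl carbene in an ether solvent at moderate temperature. The substituents of ring B then follow from connectivity alone: carbene carbon C5' (OMe), vinyl carbons C4' (OCH2OMe) and C3', CO carbon C2' (OH), alkyne carbons C6' (H) and C1'.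

Step 11
Reactants: 21 3-(benzyloxy)-2-[2-hydroxy-5-methoxy-4-(methoxymethoxy)phenyl]-5,7,8-trimethoxy-4H-chromen-4-one
Product: 22 2-(2,4-dihydroxy-5-methoxyphenyl)-3,5-dihydroxy-7,8-dimethoxy-4H-chromen-4-one
Conditions: BCl3, C6HMe5, CH2Cl2, −78 to 0 °C; then H2O, 0 °C
Reagents that add atoms: none
Why: Boron trichloride cleaves the benzyl ether (cation trapped by pentamethylbenzene), the methoxymethyl acetal and, through chelation with the C4 carbonyl, only the C5 methyl ether; the unchelated methyls at O7, O8 and O5' are expected to stay at this temperature, and the aprotic cold medium avoids acid-induced isomerisation of ring A.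

## Compound list

1 | 1,2,3,5-tetramethoxybenzene | COc1cc(OC)c(OC)c(OC)c1 | starting material
2 | 1-(2,3,4,6-tetramethoxyphenyl)ethan-1-one | CC(=O)c1c(OC)cc(OC)c(OC)c1OC | intermediate
3 | 1-(2-hydroxy-3,4,6-trimethoxyphenyl)ethan-1-one | CC(=O)c1c(OC)cc(OC)c(OC)c1O | intermediate
4 | (E)-3-(dimethylamino)-1-(2-hydroxy-3,4,6-trimethoxyphenyl)prop-2-en-1-one | CN(C)/C=C/C(=O)c1c(OC)cc(OC)c(OC)c1O | intermediate
5 | 5,7,8-trimethoxy-4H-chromen-4-one | COc1cc(OC)c2c(=O)ccoc2c1OC | intermediate
6 | 2,3-epoxy-5,7,8-trimethoxychroman-4-one (cis-fused epoxide, racemic, one enantiomer drawn) | COc1cc(OC)c2c(c1OC)O[C@@H]1O[C@@H]1C2=O | intermediate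
7 | 3-hydroxy-5,7,8-trimethoxy-4H-chromen-4-one | COc1cc(OC)c2c(=O)c(O)coc2c1OC | intermediate
8 | 3-(benzyloxy)-5,7,8-trimethoxy-4H-chromen-4-one | COc1cc(OC)c2c(=O)c(OCc3ccccc3)coc2c1OC | intermediate
9 | [3-(benzyloxy)-5,7,8-trimethoxy-4-oxo-4H-chromen-2-yl]lithium | [Li]c1oc2c(OC)c(OC)cc(OC)c2c(=O)c1OCc1ccccc1 | intermediate
10 | 3-(benzyloxy)-2-iodo-5,7,8-trimethoxy-4H-chromen-4-one | Ic1oc2c(OC)c(OC)cc(OC)c2c(=O)c1OCc1ccccc1 | intermediate
11 | trimethylsilylacetylene | C#C[Si](C)(C)C | starting material
12 | 3-(benzyloxy)-5,7,8-trimethoxy-2-[(trimethylsilyl)ethynyl]-4H-chromen-4-one | C[Si](C)(C)C#Cc1oc2c(OC)c(OC)cc(OC)c2c(=O)c1OCc1ccccc1 | intermediate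
13 | 3-(benzyloxy)-2-ethynyl-5,7,8-trimethoxy-4H-chromen-4-one | C#Cc1oc2c(OC)c(OC)cc(OC)c2c(=O)c1OCc1ccccc1 | intermediate
14 | 1-bromo-2-(methoxymethoxy)ethane | COCOCCBr | starting material
15 | (methoxymethoxy)ethene (methoxymethyl vinyl ether) | COCOC=C | intermediate
16 | chromium hexacarbonyl, Cr(CO)6 | O=C=[Cr](=C=O)(=C=O)(=C=O)(=C=O)=C=O | starting material
17 | [1-(methoxymethoxy)vinyl]lithium | [Li]C(=C)OCOC | intermediate
18 | lithium pentacarbonyl[2-(methoxymethoxy)-1-oxidoprop-2-en-1-ylidene]chromate | [Li+].COCOC(=C)C([O-])=[Cr](=C=O)(=C=O)(=C=O)(=C=O)=C=O | intermediate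
19 | pentacarbonyl[methoxy(1-(methoxymethoxy)vinyl)carbene]chromium | COCOC(=C)C(OC)=[Cr](=C=O)(=C=O)(=C=O)(=C=O)=C=O | intermediate
20 | tricarbonylchromium complex of 21, Cr(CO)3 bound η6 to ring B | COCOc1cc(O)c(-c2oc3c(OC)c(OC)cc(OC)c3c(=O)c2OCc2ccccc2)cc1OC.O=C=[Cr](=C=O)=C=O | intermediate
21 | 3-(benzyloxy)-2-[2-hydroxy-5-methoxy-4-(methoxymethoxy)phenyl]-5,7,8-trimethoxy-4H-chromen-4-one | COCOc1cc(O)c(-c2oc3c(OC)c(OC)cc(OC)c3c(=O)c2OCc2ccccc2)cc1OC | intermediate
22 | 2-(2,4-dihydroxy-5-methoxyphenyl)-3,5-dihydroxy-7,8-dimethoxy-4H-chromen-4-one | COc1cc(-c2oc3c(OC)c(OC)cc(O)c3c(=O)c2O)c(O)cc1O | target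

## Step count and risks

Total: 11 steps. Longest linear sequence: 9 steps (steps 1 to 7, then 10 and 11, from 1). The carbene arm is 2 steps (8 and 9) and joins at step 10. If 3 is bought instead of made, both counts fall by one.

**Step 10 (key step).** The conjugated, electron-poor alkyne of 13 may bind chromium slowly, so that thermal decay or self-condensation of 19 outruns insertion. O1 or the benzyloxy oxygen may also hold chromium after insertion and divert the vinylcarbene into cyclisation without CO uptake.
Fallback (sets out from 10, comes back at 22): ring B is brought in ready-made. 4-Methoxybenzene-1,3-diol is O-benzylated (BnBr, K2CO3) to 2,4-bis(benzyloxy)-1-methoxybenzene F1. N-Bromosuccinimide brominates F1 para to one benzyloxy group, giving 1,5-bis(benzyloxy)-2-bromo-4-methoxybenzene F2. Bromine–lithium exchange (n-BuLi, −78 °C) gives [2,4-bis(benzyloxy)-5-methoxyphenyl]lithium F3, and borylation (B(OMe)3, then aqueous acid) gives [2,4-bis(benzyloxy)-5-methoxyphenyl]boronic acid F4. Suzuki–Miyaura coupling of F4 with 10 (Pd(PPh3)4, K3PO4, dioxane, 80 °C) should give 3-(benzyloxy)-2-[2,4-bis(benzyloxy)-5-methoxyphenyl]-5,7,8-trimethoxy-4H-chromen-4-one F5. BCl3 with pentamethylbenzene, as in step 11, should take F5 to 22.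

**Step 9.** O-Methylation of the acylchromate may be incomplete, and the electron-rich carbene with an unsubstituted CH2 terminus may oligomerise during concentration or chromatography.
Fallback (sets out from 18, comes back at 19): 18 is not methylated directly. It is precipitated from water with Me4NBr as tetramethylammonium pentacarbonyl[2-(methoxymethoxy)-1-oxidoprop-2-en-1-ylidene]chromate F6, a storable solid. F6 is O-acylated with acetyl bromide in CH2Cl2 at −40 °C to pentacarbonyl[acetoxy(1-(methoxymethoxy)vinyl)carbene]chromium F7. F7 is not isolated; added methanol exchanges its acyloxy group for methoxy, giving 19 in solution for direct use in step 10.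

**Step 3.** The electrophilic oxidant may attack the electron-rich ring A instead of the deactivated C2=C3 bond, or the strained acetal epoxide may open unselectively (cleavage of ring C).
Fallback (sets out from 1, comes back at 8): O3 is carried in from the start. Ortho-lithiation of 1 (n-BuLi, THF, 0 °C) between two methoxyls gives (2,3,4,6-tetramethoxyphenyl)lithium F8. Acylation with 2-(benzyloxy)-N-methoxy-N-methylacetamide gives 2-(benzyloxy)-1-(2,3,4,6-tetramethoxyphenyl)ethan-1-one F9. Chelation-controlled demethylation (MgI2·OEt2, toluene, 80 °C) should free the buttressed ortho oxygen, giving 2-(benzyloxy)-1-(2-hydroxy-3,4,6-trimethoxyphenyl)ethan-1-one F10. Me2NCH(OMe)2 then gives the enaminone 2-(benzyloxy)-3-(dimethylamino)-1-(2-hydroxy-3,4,6-trimethoxyphenyl)prop-2-en-1-one F11, which closes under acid to 8. This way is shorter but is not the first choice, because the selectivity of the demethylation between the two ortho methoxyls and towards the benzyl ether is less secure.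

**Step 7.** Fluoride, acetate or adventitious hydroxide may add to the activated alkyne during desilylation, or base may trigger oligomerisation of the terminal alkyne.
Fallback (sets out from 10, comes back at 13): the ethynyl group is installed without a silyl group by Stille coupling of 10 with tributyl(ethynyl)stannane (Pd(PPh3)4, toluene, 60 °C), which gives 13 directly; no new compound is made on this way (F0).

**Step 11.** Cleavage of the C5 methyl ether may stall once boron is bound at O3 and the carbonyl, or forcing conditions may take a second methyl (at O8 or O5').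
Fallback (sets out from 21, comes back at 22): the three groups are removed one at a time by orthogonal means. Hydrogenolysis (H2, Pd/C, EtOAc) gives 3-hydroxy-2-[2-hydroxy-5-methoxy-4-(methoxymethoxy)phenyl]-5,7,8-trimethoxy-4H-chromen-4-one F12. HCl in methanol at rt removes the acetal, giving 2-(2,4-dihydroxy-5-methoxyphenyl)-3-hydroxy-5,7,8-trimethoxy-4H-chromen-4-one F13. A measured amount of AlCl3 in MeCN then cleaves only the chelated C5 methyl ether, giving 22.

## Further compounds

F1 | step 10 | 2,4-bis(benzyloxy)-1-methoxybenzene | COc1ccc(OCc2ccccc2)cc1OCc1ccccc1
F2 | step 10 | 1,5-bis(benzyloxy)-2-bromo-4-methoxybenzene | COc1cc(Br)c(OCc2ccccc2)cc1OCc1ccccc1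
F3 | step 10 | [2,4-bis(benzyloxy)-5-methoxyphenyl]lithium | [Li]c1cc(OC)c(OCc2ccccc2)cc1OCc1ccccc1
F4 | step 10 | [2,4-bis(benzyloxy)-5-methoxyphenyl]boronic acid | COc1cc(B(O)O)c(OCc2ccccc2)cc1OCc1ccccc1
F5 | step 10 | 3-(benzyloxy)-2-[2,4-bis(benzyloxy)-5-methoxyphenyl]-5,7,8-trimethoxy-4H-chromen-4-one | COc1cc(-c2oc3c(OC)c(OC)cc(OC)c3c(=O)c2OCc2ccccc2)c(OCc2ccccc2)cc1OCc1ccccc1
F6 | step 9 | tetramethylammonium pentacarbonyl[2-(methoxymethoxy)-1-oxidoprop-2-en-1-ylidene]chromate | C[N+](C)(C)C.COCOC(=C)C([O-])=[Cr](=C=O)(=C=O)(=C=O)(=C=O)=C=O
F7 | step 9 | pentacarbonyl[acetoxy(1-(methoxymethoxy)vinyl)carbene]chromium | COCOC(=C)C(OC(C)=O)=[Cr](=C=O)(=C=O)(=C=O)(=C=O)=C=O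
F8 | step 3 | (2,3,4,6-tetramethoxyphenyl)lithium | [Li]c1c(OC)cc(OC)c(OC)c1OC
F9 | step 3 | 2-(benzyloxy)-1-(2,3,4,6-tetramethoxyphenyl)ethan-1-one | COc1cc(OC)c(C(=O)COCc2ccccc2)c(OC)c1OC
F10 | step 3 | 2-(benzyloxy)-1-(2-hydroxy-3,4,6-trimethoxyphenyl)ethan-1-one | COc1cc(OC)c(C(=O)COCc2ccccc2)c(O)c1OC
F11 | step 3 | 2-(benzyloxy)-3-(dimethylamino)-1-(2-hydroxy-3,4,6-trimethoxyphenyl)prop-2-en-1-one (dimethylamino group anti to the carbonyl) | CN(C)/C=C(OCc1ccccc1)/C(=O)c1c(OC)cc(OC)c(OC)c1O
F0 | step 7 | none | none
F12 | step 11 | 3-hydroxy-2-[2-hydroxy-5-methoxy-4-(methoxymethoxy)phenyl]-5,7,8-trimethoxy-4H-chromen-4-one | COCOc1cc(O)c(-c2oc3c(OC)c(OC)cc(OC)c3c(=O)c2O)cc1OC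
F13 | step 11 | 2-(2,4-dihydroxy-5-methoxyphenyl)-3-hydroxy-5,7,8-trimethoxy-4H-chromen-4-one | COc1cc(-c2oc3c(OC)c(OC)cc(OC)c3c(=O)c2O)c(O)cc1O
A1 | alternative 1 | methylene-bridged (3-O to 2'-O) 4'-benzyloxy-5,7,8,5'-tetramethoxyflavonol | COc1cc(OC)c2c(=O)c3OCOc4cc(OCc5ccccc5)c(OC)cc4-c3oc2c1OC
A2 | alternative 1 | 3-{[5-(benzyloxy)-2-bromo-4-methoxyphenoxy]methoxy}-5,7,8-trimethoxychromen-4-one | COc1cc(OC)c2c(=O)c(OCOc3cc(OCc4ccccc4)c(OC)cc3Br)coc2c1OC
A3 | alternative 2 | 2-[2,4-bis(benzyloxy)-5-methoxyphenyl]-7-methoxy-5-(methoxymethoxy)chromen-4-one | COCOc1cc(OC)cc2oc(-c3cc(OC)c(OCc4ccccc4)cc3OCc3ccccc3)cc(=O)c12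
A4 | alternative 2 | 5-methoxy-3-(methoxymethoxy)-2-(trimethylsilyl)phenyl trifluoromethanesulfonate | COCOc1cc(OC)cc(OS(=O)(=O)C(F)(F)F)c1[Si](C)(C)C
A5 | alternative 2 | 3-[2,4-bis(benzyloxy)-5-methoxyphenyl]prop-2-ynoic acid | COc1cc(C#CC(=O)O)c(OCc2ccccc2)cc1OCc1ccccc1
A6 | alternative 3 | 3-benzyloxy-2-[2,4-bis(benzyloxy)-5-methoxyphenyl]-5,7-dihydroxy-8-methoxychromen-4-one | COc1c(O)cc(O)c2c(=O)c(OCc3ccccc3)c(-c3cc(OC)c(OCc4ccccc4)cc3OCc3ccccc3)oc12
A7 | alternative 3 | tert-butyl 4-{5-(benzyloxy)-6-[2,4-bis(benzyloxy)-5-methoxyphenyl]-4-oxo-4H-pyran-2-yl}-4-methoxy-3-oxobutanoate (racemic) | COC(C(=O)CC(=O)OC(C)(C)C)c1cc(=O)c(OCc2ccccc2)c(-c2cc(OC)c(OCc3ccccc3)cc2OCc2ccccc2)o1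
A8 | alternative 3 | kojic acid, 5-hydroxy-2-(hydroxymethyl)-4H-pyran-4-one | OCc1cc(=O)c(O)co1
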